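**Retrosynthetic overview**

1. Target 17 is a (2S)-flavanone whose phloroglucinol ring A (C4a, C5–C8, C8a) carries the farnesyl group on C6, between the C5 and C7 hydroxyls. Late C-farnesylation or a chalcone closure would have to choose between C6 and C8.
2. Ring A is therefore made last, by closing C4a–C5 in keto ester 15 (intramolecular Claisen, then aromatisation). The ether oxygen O1 already joins C2 to C8a in the dihydropyranone ring C, and the farnesyl group sits on the carbon between the C7 ketone and the C5 ester, so only the 6-isomer can form.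
3. 15 is cut at C7–C6: decarboxylative Claisen of pyranone-acetic acid 9 with farnesylmalonate half ester 13. This keeps strong base away from the dihydropyranone, whose C3 enolate would expel O1 and scramble C2.
4. Ring C comes from acid cyclodehydration of a δ-hydroxy-β-diketone (O1–C8a), made by acylating acetoacetate dianion with hydroxy ester 4 (C4–C4a). C2 is set by asymmetric transfer hydrogenation of aroylacetate 3.
5. Ring order: B (bought) → C (step 4) → A (step 9); the two B-ring MOM ethers are removed last.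

Key step: step 9

Remark on the chemistry: flavanone numbering (O1, C2–C4, C4a, C5–C8, C8a) is used for the corresponding atoms of all intermediates. "Farnesyl" means (2E,6E)-3,7,11-trimethyldodeca-2,6,10-trien-1-yl. Compound 15 is assumed to be a mixture of C6 epimers and keto–enol forms, which does not matter because C6 becomes sp2 in step 9.

**Route**

Step 1
Reactants: 1 3′,5′-dihydroxyacetophenone
Product: 2 1-[3,5-bis(methoxymethoxy)phenyl]ethan-1-one
Conditions: MOMCl (2.5 equiv), iPr2NEt (3 equiv), CH2Cl2, 0 °C → rt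
Reagents that add atoms: chloromethyl methyl ether, COCCl
Why: O-alkylation of both phenols as MOM ethers with a hindered amine base; the ketone is not affected.

Step 2
Reactants: 2 1-[3,5-bis(methoxymethoxy)phenyl]ethan-1-one
Product: 3 methyl 3-[3,5-bis(methoxymethoxy)phenyl]-3-oxopropanoate
Conditions: NaH (2.5 equiv), (MeO)2CO (5 equiv), THF, reflux; then AcOH, 0 °C
Reagents that add atoms: dimethyl carbonate, COC(=O)OC
Why: Crossed Claisen condensation of the methyl ketone enolate with dimethyl carbonate, driven by irreversible deprotonation of the β-keto ester formed.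

Step 3
Reactants: 3 methyl 3-[3,5-bis(methoxymethoxy)phenyl]-3-oxopropanoate
Product: 4 methyl (3S)-3-[3,5-bis(methoxymethoxy)phenyl]-3-hydroxypropanoate
Conditions: RuCl(p-cymene)[(S,S)-TsDPEN] (1 mol %), HCO2H/Et3N (5:2), DMF, 30 °C
Reagents that add atoms: none
Why: Noyori–Ikariya asymmetric transfer hydrogenation of an aryl ketone; the (S,S)-TsDPEN–Ru hydride should deliver hydrogen to the Re face of the carbonyl, as with acetophenone-type substrates, and so set the (S)-carbinol that becomes C2.

Step 4
Reactants: 4 methyl (3S)-3-[3,5-bis(methoxymethoxy)phenyl]-3-hydroxypropanoate; 5 allyl acetoacetate (prop-2-en-1-yl 3-oxobutanoate)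
Product: 8 prop-2-en-1-yl 2-{(2S)-2-[3,5-bis(methoxymethoxy)phenyl]-4-oxo-3,4-dihydro-2H-pyran-6-yl}acetate, via allyl acetoacetate dianion 6 (not isolated), via hydroxy diketo ester 7 (not isolated)
Conditions: 5 (3.5 equiv), NaH, THF, 0 °C, then n-BuLi, 0 °C; 4, −78 → 0 °C; aq. HCl work-up; TsOH·H2O (5 mol %), CH2Cl2, rt
Reagents that add atoms: none
Why: Claisen acylation of the acetoacetate dianion at its terminal carbon by the methyl ester (the excess covers the carbinol proton and the acidic product), then acid-catalysed cyclodehydration of the δ-hydroxy-β-diketone through its six-membered hemiketal to the 2,3-dihydro-4H-pyran-4-one; the C2 carbinol centre takes no part, and O1 is fixed on C8a.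

Step 5
Reactants: 8 prop-2-en-1-yl 2-{(2S)-2-[3,5-bis(methoxymethoxy)phenyl]-4-oxo-3,4-dihydro-2H-pyran-6-yl}acetate
Product: 9 2-{(2S)-2-[3,5-bis(methoxymethoxy)phenyl]-4-oxo-3,4-dihydro-2H-pyran-6-yl}acetic acid
Conditions: Pd(PPh3)4 (3 mol %), morpholine (3 equiv), THF, 0 °C → rt; cold aq. citric acid
Reagents that add atoms: none
Why: Pd(0)-catalysed allyl transfer to morpholine (Tsuji–Trost deallylation) frees the acid under neutral conditions at or below room temperature, so the MOM ethers and the C2–O1 bond are left alone and the vinylogous β-keto acid should not decarboxylate.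

Step 6
Reactants: 10 dimethyl malonate; 11 (2E,6E)-farnesyl bromide
Product: 12 dimethyl 2-[(2E,6E)-3,7,11-trimethyldodeca-2,6,10-trien-1-yl]propanedioate
Conditions: 10 (1.5 equiv), NaH (1.2 equiv), THF, 0 °C; 11, 0 °C → rt
Reagents that add atoms: none
Why: Malonic ester alkylation by SN2 displacement at the primary allylic bromide, which keeps both E double bonds; excess malonate suppresses dialkylation.

Step 7
Reactants: 12 dimethyl 2-[(2E,6E)-3,7,11-trimethyldodeca-2,6,10-trien-1-yl]propanedioate
Product: 13 potassium 3-methoxy-3-oxo-2-[(2E,6E)-3,7,11-trimethyldodeca-2,6,10-trien-1-yl]propanoate (racemic)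
Conditions: KOH (1.0 equiv), MeOH, 0 °C → rt
Reagents that add atoms: potassium hydroxide, [K+].[OH-]
Why: Half-saponification of a malonic diester with one equivalent of hydroxide; the carboxylate formed deactivates the second ester.

Step 8
Reactants: 9 2-{(2S)-2-[3,5-bis(methoxymethoxy)phenyl]-4-oxo-3,4-dihydro-2H-pyran-6-yl}acetic acid; 13 potassium methyl 2-farnesylmalonate
Product: 15 methyl 2-farnesyl-3-oxo-4-{(2S)-2-[3,5-bis(methoxymethoxy)phenyl]-4-oxo-3,4-dihydro-2H-pyran-6-yl}butanoate (C6 epimers), via acyl imidazolide 14 (not isolated)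
Conditions: 9, CDI (1.1 equiv), THF, rt; then 13 (1.5 equiv), MgCl2 (1.5 equiv), Et3N (2 equiv), THF/MeCN, rt → 40 °C; cold aq. citric acid
Reagents that add atoms: none
Why: Masamune–Brooks decarboxylative Claisen condensation: the acyl imidazolide acylates the magnesium enolate of the malonate half ester and CO2 is lost, which forms C7–C6 with the farnesyl group already on C6 and uses only weak bases, so that no C3 enolate can expel O1.

Step 9
Reactants: 15 methyl 2-farnesyl-3-oxo-4-{(2S)-2-[3,5-bis(methoxymethoxy)phenyl]-4-oxo-3,4-dihydro-2H-pyran-6-yl}butanoate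
Product: 16 (2S)-2-[3,5-bis(methoxymethoxy)phenyl]-6-farnesyl-5,7-dihydroxy-2,3-dihydro-4H-chromen-4-one
Conditions: DBU (3 equiv), THF, 0 °C → rt, Ar; pH 5 buffer quench
Reagents that add atoms: none
Why: Proposed new method: DBU ionises C8–H, and in the resulting dienolate (O7–C7=C8–C8a=C4a, also conjugated to C4=O) the terminal carbon C4a is nucleophilic and adds to the C5 ester carbonyl; methoxide is expelled and loss of the C4a and C6 protons aromatises the ring to the 5,7-diol. The closest known reaction is the base-mediated Claisen cyclisation of 3,5,7-triketo esters to acylphloroglucinols, here run on a triketide whose C4/C8a carbonyl pair is held as the cyclic vinylogous ester. Ring A closes by a 6-exo-trig acyl substitution in which the dienolate carbons C8a and C8 lie inside the new ring (enolendo). No stereocentre is formed: C2 from step 3 lies outside the reacting system and C6 becomes sp2, so both C6 epimers converge. The step needs C-acylation at C4a only, and the substrate secures this because the ether oxygen sits between C2 and C8a before ring A exists, attack of C8 or C6 on the ester would give four-membered rings, and aldol attack of C6 on C4 gives a quaternary adduct that can only revert. A non-nucleophilic amidine in an aprotic solvent is chosen so that C8–H and C6–H are ionised while C3–H is not, which should keep E1cB opening of O1–C2 and alkoxide retro-Claisen cleavage from competing.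

Step 10
Reactants: 16 (2S)-2-[3,5-bis(methoxymethoxy)phenyl]-6-farnesyl-5,7-dihydroxy-2,3-dihydro-4H-chromen-4-one
Product: 17 (2S)-2-(3,5-dihydroxyphenyl)-6-farnesyl-5,7-dihydroxy-2,3-dihydro-4H-chromen-4-one (CNP0186816.1)
Conditions: 3 M aq. HCl/MeOH (1:5), 40 °C, stopped at full conversion
Reagents that add atoms: none
Why: Acid-catalysed acetal exchange of the two aryl MOM ethers with methanol; the medium is not basic, so C2 is not scrambled through the chalcone, and short exposure at moderate temperature should spare the farnesyl alkenes.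

**Compound list**

1 | 3′,5′-dihydroxyacetophenone | CC(=O)c1cc(O)cc(O)c1 | starting material
2 | 1-[3,5-bis(methoxymethoxy)phenyl]ethan-1-one | CC(=O)c1cc(OCOC)cc(OCOC)c1 | intermediate
3 | methyl 3-[3,5-bis(methoxymethoxy)phenyl]-3-oxopropanoate | COC(=O)CC(=O)c1cc(OCOC)cc(OCOC)c1 | intermediate
4 | methyl (3S)-3-[3,5-bis(methoxymethoxy)phenyl]-3-hydroxypropanoate | COC(=O)C[C@H](O)c1cc(OCOC)cc(OCOC)c1 | intermediate
5 | allyl acetoacetate (prop-2-en-1-yl 3-oxobutanoate) | CC(=O)CC(=O)OCC=C | starting material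
6 | allyl acetoacetate dianion (sodium lithium salt) | C=C([O-])C=C([O-])OCC=C.[Li+].[Na+] | intermediate
7 | prop-2-en-1-yl (7S)-7-[3,5-bis(methoxymethoxy)phenyl]-7-hydroxy-3,5-dioxoheptanoate | C=CCOC(=O)CC(=O)CC(=O)C[C@H](O)c1cc(OCOC)cc(OCOC)c1 | intermediate
8 | prop-2-en-1-yl 2-{(2S)-2-[3,5-bis(methoxymethoxy)phenyl]-4-oxo-3,4-dihydro-2H-pyran-6-yl}acetate | C=CCOC(=O)CC1=CC(=O)C[C@@H](c2cc(OCOC)cc(OCOC)c2)O1 | intermediate
9 | 2-{(2S)-2-[3,5-bis(methoxymethoxy)phenyl]-4-oxo-3,4-dihydro-2H-pyran-6-yl}acetic acid | OC(=O)CC1=CC(=O)C[C@@H](c2cc(OCOC)cc(OCOC)c2)O1 | intermediate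
10 | dimethyl malonate | COC(=O)CC(=O)OC | starting material
11 | (2E,6E)-farnesyl bromide | CC(C)=CCC/C(C)=C/CC/C(C)=C/CBr | starting material
12 | dimethyl 2-[(2E,6E)-3,7,11-trimethyldodeca-2,6,10-trien-1-yl]propanedioate | COC(=O)C(C/C=C(\C)CC/C=C(\C)CCC=C(C)C)C(=O)OC | intermediate
13 | potassium 3-methoxy-3-oxo-2-[(2E,6E)-3,7,11-trimethyldodeca-2,6,10-trien-1-yl]propanoate (racemic) | COC(=O)C(C/C=C(\C)CC/C=C(\C)CCC=C(C)C)C(=O)[O-].[K+] | intermediate
14 | 1-(1H-imidazol-1-yl)-2-{(2S)-2-[3,5-bis(methoxymethoxy)phenyl]-4-oxo-3,4-dihydro-2H-pyran-6-yl}ethan-1-one | O=C(CC1=CC(=O)C[C@@H](c2cc(OCOC)cc(OCOC)c2)O1)n1ccnc1 | intermediate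
15 | methyl 2-farnesyl-3-oxo-4-{(2S)-2-[3,5-bis(methoxymethoxy)phenyl]-4-oxo-3,4-dihydro-2H-pyran-6-yl}butanoate (C6 epimers) | COC(=O)C(C/C=C(\C)CC/C=C(\C)CCC=C(C)C)C(=O)CC1=CC(=O)C[C@@H](c2cc(OCOC)cc(OCOC)c2)O1 | intermediate
16 | (2S)-2-[3,5-bis(methoxymethoxy)phenyl]-6-farnesyl-5,7-dihydroxy-2,3-dihydro-4H-chromen-4-one | CC(C)=CCC/C(C)=C/CC/C(C)=C/Cc1c(O)cc2c(c1O)C(=O)C[C@@H](c1cc(OCOC)cc(OCOC)c1)O2 | intermediate
17 | (2S)-2-(3,5-dihydroxyphenyl)-6-farnesyl-5,7-dihydroxy-2,3-dihydro-4H-chromen-4-one | CC(C)=CCC/C(C)=C/CC/C(C)=C/Cc1c(O)cc2c(c1O)C(=O)C[C@@H](c1cc(O)cc(O)c1)O2 | target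

**Step count and risks**

Total step count: 10. Longest linear sequence: 8 steps (steps 1, 2, 3, 4, 5, 8, 9, 10).

Steps most likely to fail:

1. Step 9 (key step, proposed new method).
   - Risk: the dienolate may rest as the C6 enolate, in which the ester is a poor electrophile, so that C4a-acylation is slow. Traces of methoxide may cleave the β-keto ester by retro-Claisen. Long exposure of product 16 to base may open the flavanone to the chalcone and erode the C2 configuration; this would be checked by chiral HPLC.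
   - Fallback (known chemistry): ring A is bought and the heterocycle is closed last by Mitsunobu etherification. It sets out from β-keto ester 3 and bromide 11, with phloroglucinol as an extra commercial material, and comes back at target 17.
   - B-ring piece: transfer hydrogenation of 3 with the (R,R)-TsDPEN catalyst should give methyl (3R)-3-[3,5-bis(methoxymethoxy)phenyl]-3-hydroxypropanoate F1. It is silylated (TBSCl, imidazole) to the tert-butyldimethylsilyl ether F2 and converted (MeNHOMe·HCl, iPrMgCl) into the Weinreb amide F3.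
   - A-ring piece: phloroglucinol is bis-protected (MOMCl, iPr2NEt) to 3,5-bis(methoxymethoxy)phenol F4 and silylated (TIPSCl, imidazole) to the triisopropylsilyl ether F5. Lithiation between the two MOM ethers (n-BuLi, THF, 0 °C), transmetalation (CuBr·SMe2) and reaction with 11 give the 4-farnesyl arene F6.
   - Coupling and closure: a second MOM-directed lithiation next to the silyl ether (n-BuLi, TMEDA, −40 °C, to limit benzylic metalation) and addition to F3 give the aryl ketone F7. TBAF/AcOH removes both silyl groups to give the phenol carbinol F8. Mitsunobu closure (PPh3, DIAD) through the only free phenol, with inversion at the carbinol, gives (2S)-6-farnesyl-5,7,3′,5′-tetrakis(methoxymethoxy)flavanone F9. The 6-position of the farnesyl group is fixed by the silyl/MOM differentiation.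
   - HCl/MeOH as in step 10 then gives 17.

2. Step 8.
   - Risk: the vinylogous β-keto acid 9 may decarboxylate, its imidazolide may self-condense through a ketene, and the α-substituted malonate may acylate slowly.
   - Fallback: the bond C8–C7 is made instead of C7–C6 and the free acid is avoided. It sets out from allyl ester 8 and salt 13 and comes back at 15.
   - 13 with oxalyl chloride (cat. DMF, CH2Cl2, 0 °C) gives methyl 2-(chlorocarbonyl)-5,9,13-trimethyltetradeca-4,8,12-trienoate F10.
   - C-acylation of the magnesium enolate of 8 (MgCl2, Et3N, MeCN) at C8 gives the acylated allyl ester F11.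
   - Pd(PPh3)4/morpholine then removes the allyl group and the resulting β-keto acid loses CO2 (Tsuji-type deallylation–decarboxylation) to give 15.

3. Step 4.
   - Risk: the alkoxide of 4 may slow the acylation, and during the acid treatment lactonisation of the diketo ester to a 4-hydroxy-2-pyranone or dehydration of the benzylic carbinol may compete with hemiketal dehydration.
   - Fallback: the carbinol is protected and the diketo ester is made through a dioxinone. It sets out from 4 and comes back at 8.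
   - 4 is silylated (TESCl, imidazole) to the triethylsilyl ether F12.
   - The lithium dienolate of 2,2,6-trimethyl-4H-1,3-dioxin-4-one (LiHMDS, THF, −78 °C) is acylated by F12 to give the keto-dioxinone F13.
   - Thermolysis in toluene with allyl alcohol (110 °C, acylketene trapping) gives the silyl-protected allyl diketo ester F14.
   - TsOH·H2O in wet CH2Cl2 removes the silyl group and cyclodehydrates to 8.

**Further compounds**

F1 | step 9 | methyl (3R)-3-[3,5-bis(methoxymethoxy)phenyl]-3-hydroxypropanoate | COC(=O)C[C@@H](O)c1cc(OCOC)cc(OCOC)c1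
F2 | step 9 | methyl (3R)-3-[3,5-bis(methoxymethoxy)phenyl]-3-[(tert-butyldimethylsilyl)oxy]propanoate | COC(=O)C[C@@H](O[Si](C)(C)C(C)(C)C)c1cc(OCOC)cc(OCOC)c1
F3 | step 9 | (3R)-3-[3,5-bis(methoxymethoxy)phenyl]-3-[(tert-butyldimethylsilyl)oxy]-N-methoxy-N-methylpropanamide | CON(C)C(=O)C[C@@H](O[Si](C)(C)C(C)(C)C)c1cc(OCOC)cc(OCOC)c1
F4 | step 9 | 3,5-bis(methoxymethoxy)phenol | COCOc1cc(O)cc(OCOC)c1
F5 | step 9 | [3,5-bis(methoxymethoxy)phenoxy]tri(propan-2-yl)silane | COCOc1cc(O[Si](C(C)C)(C(C)C)C(C)C)cc(OCOC)c1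
F6 | step 9 | [4-farnesyl-3,5-bis(methoxymethoxy)phenoxy]tri(propan-2-yl)silane | COCOc1cc(O[Si](C(C)C)(C(C)C)C(C)C)cc(OCOC)c1C/C=C(\C)CC/C=C(\C)CCC=C(C)C
F7 | step 9 | (3R)-3-[3,5-bis(methoxymethoxy)phenyl]-3-[(tert-butyldimethylsilyl)oxy]-1-{3-farnesyl-2,4-bis(methoxymethoxy)-6-[(triisopropylsilyl)oxy]phenyl}propan-1-one | COCOc1cc(O[Si](C(C)C)(C(C)C)C(C)C)c(C(=O)C[C@@H](O[Si](C)(C)C(C)(C)C)c2cc(OCOC)cc(OCOC)c2)c(OCOC)c1C/C=C(\C)CC/C=C(\C)CCC=C(C)C
F8 | step 9 | (3R)-3-[3,5-bis(methoxymethoxy)phenyl]-1-[3-farnesyl-6-hydroxy-2,4-bis(methoxymethoxy)phenyl]-3-hydroxypropan-1-one | COCOc1cc(O)c(C(=O)C[C@@H](O)c2cc(OCOC)cc(OCOC)c2)c(OCOC)c1C/C=C(\C)CC/C=C(\C)CCC=C(C)C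
F9 | step 9 | (2S)-2-[3,5-bis(methoxymethoxy)phenyl]-6-farnesyl-5,7-bis(methoxymethoxy)-2,3-dihydro-4H-chromen-4-one | CC(C)=CCC/C(C)=C/CC/C(C)=C/Cc1c(OCOC)cc2c(c1OCOC)C(=O)C[C@@H](c1cc(OCOC)cc(OCOC)c1)O2
F10 | step 8 | methyl 2-(chlorocarbonyl)-5,9,13-trimethyltetradeca-4,8,12-trienoate (4E,8E) | COC(=O)C(C/C=C(\C)CC/C=C(\C)CCC=C(C)C)C(=O)Cl
F11 | step 8 | 1-allyl 5-methyl 2-{(2S)-2-[3,5-bis(methoxymethoxy)phenyl]-4-oxo-3,4-dihydro-2H-pyran-6-yl}-4-farnesyl-3-oxopentanedioate | C=CCOC(=O)C(C(=O)C(C/C=C(\C)CC/C=C(\C)CCC=C(C)C)C(=O)OC)C1=CC(=O)C[C@@H](c2cc(OCOC)cc(OCOC)c2)O1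
F12 | step 4 | methyl (3S)-3-[3,5-bis(methoxymethoxy)phenyl]-3-[(triethylsilyl)oxy]propanoate | COC(=O)C[C@H](O[Si](CC)(CC)CC)c1cc(OCOC)cc(OCOC)c1
F13 | step 4 | 6-{(4S)-4-[3,5-bis(methoxymethoxy)phenyl]-2-oxo-4-[(triethylsilyl)oxy]butyl}-2,2-dimethyl-4H-1,3-dioxin-4-one | CC1(C)OC(=O)C=C(CC(=O)C[C@H](O[Si](CC)(CC)CC)c2cc(OCOC)cc(OCOC)c2)O1
F14 | step 4 | prop-2-en-1-yl (7S)-7-[3,5-bis(methoxymethoxy)phenyl]-3,5-dioxo-7-[(triethylsilyl)oxy]heptanoate | C=CCOC(=O)CC(=O)CC(=O)C[C@H](O[Si](CC)(CC)CC)c1cc(OCOC)cc(OCOC)c1
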